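The numbers in the tables are calculated with constants of no real substance; scatter was added.

Read the first readings of a run as a half-life, then ask where that pace ends.

| setting | summer | dawn | flask |
|---|---|---|---|
| X | 1 M | 1.6 M | 0.73 M |
| G | 34 mM (held) | 34 mM (held) | 34 mM (held) |
| remark | run made earlier | run made earlier |  |
| time |  |  | 3.0 d |

| run | time / d | J / % |
|---|---|---|
| summer | 0.833 | 62 |
| summer | 1.67 | 83 |
| summer | 2.50 | 94 |
| summer | 3.00 | 91 |
| dawn | 0.833 | 60 |
| dawn | 1.67 | 81 |
| dawn | 2.50 | 88 |
| dawn | 3.00 | 93 |

(each reading ± 2 percentage points)

- the numbers in the tables scatter with a standard deviation of 2 percentage points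
- at the start none of G is in solution

- how much J there is at 3.0 d, in percent of the X charged
- the change that raises the amount of J at 3.0 d, in percent of the X charged most ("none" if none brings more than 2 percentage points) (eta / theta / none)
- amount of J at 3.0 d, in percent of the X charged, after eta

- eta: doubling the saturation concentration of G, all else as stated
- theta: doubling the transfer coefficient of G, all else as stated

At 0.833 d, J stands at 62% in summer and 60% in dawn. That gap is about the scatter, though dawn holds 1.60 times the X. The percent reading at that time therefore does not follow the charge in these two runs, which fits a first-order fall, or a pseudo-first-order one if dissolved G holds steady. The mean of these two readings gives the early half-life τ, the half-life of X implied by a plain first-order fall, with X taken as the charge less J: 0.613 d.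

The first way to the answer runs τ on to 3.0 d and gives 96.6% of J. The second way takes the mean of the four late readings, 91.5%. The two ways part by 5.1 percentage points, while such a mean scatters by 1 point. The first way is the one that cheats, since the late mean stands lower than it. The reckoning here commits to the late mean. These runs hold G at one value, so they give no reckoning of eta.

The forecast gives 93%, names eta and puts J after it at 97%, adding: “The order in G is assumed, not shown by these runs.”

The flask gives 93.0%. The best change is eta, which adds 4.4 points and reaches 97.4%, more than the 0.13 points that theta adds.

    G ⇌ Z, rate k1*(csat - [Z]) (kL = 0.00449 s⁻¹)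
    Z ⇌ L (K = 32.7, k = 1.19 × 10⁻⁵ s⁻¹)
    X + Z ⇌ J (K = 1100 L mol⁻¹, k = 4.21 × 10⁻⁴ L mol⁻¹ s⁻¹)
    X → D (k = 3.19 × 10⁻⁷ s⁻¹)

In the flask, the forward step X + Z → J by itself gives X a half-life of 0.58 d at 0.579 d, and 3.0 d spans 5.17 such half-lives. The flask holds X at 17.4% at 1.50 d, where τ gives 18.3%, and at 4.66% at 3.00 d, where τ gives 3.36%. A neighbour flask, the same charge read at 20 h, the time of the readings behind τ, gets 61.0% of J from τ and holds 61.3%.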